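The earlier runs and the new flask are calculated for substances that don't exist; the scatter is artificial.

**Early times.** At early times the violet run, an earlier flask, climbs with no lag above the scatter: target stands at 2.6% after 1.00 min and 13.3% after 5.00 min. That is a rate r = 0.665 mM min⁻¹.

| setting | violet | Saturday's | Tuesday's |
|---|---|---|---|
| starting material | 25 mM | 25 mM | 50 mM |
| second substrate | 25 mM | 25.0 mM | 25.0 mM |
| reagent | 15 mM | 15.0 mM | 15.0 mM |
| free catalyst | 0.38 mM | 0.25 mM | 0.25 mM |
| impurity | 35 µM | 35 µM | 35 µM |
| remark | run made earlier |  |  |
| time |  | 1.0 h | 0.60 h |

violet run (percent of the starting material charged)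

| time / min | target / % | starting material / % |
|---|---|---|
| 1.00 | 2.6 | 97.1 |
| 2.00 | 5.3 | 94.3 |
| 5.00 | 13.3 | 86.9 |
| 12.0 | 26.8 | 72.8 |

(standard deviation of a reading: 0.3 percentage points)

- no earlier run changes the charge of free catalyst; that part of a forecast is a guess

- the winner by amount of target, in percent of the starting material charged; "neither" if no more than 2 percentage points parts them (Saturday's / Tuesday's / neither)
- how much target is there at the end, in percent of the starting material charged: Saturday's
- how much target is there at the end, in percent of the starting material charged: Tuesday's

**Reagent clock.** I take one reagent per target and define the clock τ as reagent charge over r, which gives 22.6 min in the violet run. No run varies the catalyst, so scaling r with its charge is a guess. It gives Saturday's τ = 34.3 min, shorter than its 60 min. If the extra starting material does not slow Tuesday's flask, its τ is no longer, and that is barely inside its 36 min. The clock is rough, but on this ladder the stop is the last rung.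

**The ceiling.** By my reckoning, then, a balance should matter more at the stop than a rate. Reagent is the limiting reagent, and the ceiling C, reagent charge over starting-material charge, bounds target: 60.0% for Saturday's and 30.0% for Tuesday's, which is half. The readings follow neither second substrate nor reagent, so I give these as bounds, not estimates. I expect Saturday's to win.

**The forecast.** It says Saturday's, with 52% for Saturday's and 29% for Tuesday's, “capping target at 15 mM”. Its Saturday's value comes from its rate law, while its Tuesday's value rests on that cap, the same balance as my ceiling C for that flask.

**The result.** Saturday's gives 33.9% and Tuesday's 21.8%, so Saturday's wins, with reagent at 0% and 0% of charge.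

    starting material + free catalyst ⇌ catalyst intermediate A (K = 120 M⁻¹, k = 92.8 M⁻¹ min⁻¹)
    reagent + catalyst intermediate A → free catalyst + target (k = 2860 M⁻¹ min⁻¹)
    second substrate + free catalyst ⇌ catalyst intermediate B (K = 40.0 M⁻¹, k = 77.8 M⁻¹ min⁻¹)
    reagent + catalyst intermediate B → free catalyst + second product (k = 2240 M⁻¹ min⁻¹)
    free catalyst + impurity → spent catalyst (k = 2.78 × 10⁵ M⁻¹ min⁻¹)

In Saturday's, at 0.184 h, reagent feeds target 1.2 times as fast as second product. At the end, Saturday's holds 8.48 mM of target beside 6.52 mM of second product, which together match the 15.0 mM charged, and its target is 56.6% of C.

**Second flask.** The neighbour like Saturday's with 25 mM of reagent has C = 100%, and Saturday's share of that gives 56.6%. The computed flask gives 54.9%.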